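## Retrosynthetic overview

1. The ten-membered ring is closed last at C9–C10: a seco bromo-aldehyde gives the Z-enone directly by a nickel/photoredox/HAT coupling of the formyl C–H with the alkenyl bromide.
2. The seco aldehyde comes from oxidative cleavage of an allyl group; both oxiranes (all four stereocentres) and both acetates come from one double Sharpless epoxidation with in situ acetylation of an achiral bis-allylic diol.
3. The diol's skipped diene is cut at C5–C6: copper-catalysed coupling of an alkenylmagnesium (fragment A) with an allylic bromide (fragment B).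
4. Fragment A: 3-(trimethylsilyl)propargyl alcohol + allylMgBr (anti-carbomagnesiation fixes C4=C5), then a bromo-Wittig with a salt made from bromoethane. Fragment B: butynediol + allylMgBr/I2, then Pd methylation (fixes C7=C11).
5. Ring order: the two oxiranes first (step 15), the cyclodecenone last (step 17).

Assumption: atom labels follow germacrane numbering (ring C1–C10; C14 = methyl on C10; C15 = CH2OAc carbon on C4; C11 = spiro-oxirane carbon on C7, carrying C12H2OAc and C13H3), and commercial solutions of allylmagnesium bromide and methylzinc chloride count as purchasable.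

## Route

Step 1
Reactants: 1 bromoethane
Product: 2 ethyltriphenylphosphonium bromide
Conditions: PPh3, toluene, 110 °C
Reagents that add atoms: triphenylphosphine, c1ccc(cc1)P(c1ccccc1)c1ccccc1
Why: SN2 quaternisation of the phosphine by a primary bromide (phosphonium salt formation) is clean and the salt crystallises from toluene.

Step 2
Reactants: 2 ethyltriphenylphosphonium bromide
Product: 4 (1-bromoethyl)triphenylphosphonium bromide, via ethylidenetriphenylphosphorane 3 (not isolated)
Conditions: n-BuLi, THF, 0 °C; then Br2, −78 °C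
Reagents that add atoms: bromine, BrBr
Why: Deprotonation gives the ylide and electrophilic bromination at the ylide carbon returns the α-bromo phosphonium salt (Smithers-type α-halo Wittig salt synthesis); the CHBr centre is racemic and disappears in step 7.

Step 3
Reactants: 5 3-(trimethylsilyl)prop-2-yn-1-ol; 6 allylmagnesium bromide
Product: 8 (2E)-2-[(trimethylsilyl)methylidene]pent-4-en-1-ol, via alkenylmagnesium alkoxide 7 (not isolated)
Conditions: allylMgBr (3 equiv), Et2O, 0 °C to reflux; then aq. NH4Cl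
Reagents that add atoms: none
Why: Hydroxyl-directed anti-carbomagnesiation of a propargylic alcohol (Richey/Fallis-type allylmagnesiation) puts allyl on C4 and Mg on the silicon-bearing C5, chelated cis to CH2O, so after protonation SiMe3 is cis to the allyl group and the C4=C5 geometry is fixed.

Step 4
Reactants: 8 (2E)-2-[(trimethylsilyl)methylidene]pent-4-en-1-ol
Product: 9 tert-butyl(diphenyl){[(2E)-2-[(trimethylsilyl)methylidene]pent-4-en-1-yl]oxy}silane
Conditions: TBDPSCl, imidazole, DMF, 0 °C to rt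
Reagents that add atoms: tert-butyl(chloro)diphenylsilane, CC(C)(C)[Si](Cl)(c1ccccc1)c1ccccc1
Why: Standard silyl ether formation on a primary allylic alcohol; the TBDPS group survives steps 5 to 13.

Step 5
Reactants: 9 tert-butyl(diphenyl){[(2E)-2-[(trimethylsilyl)methylidene]pent-4-en-1-yl]oxy}silane
Product: 11 (4E)-4-{[(tert-butyldiphenylsilyl)oxy]methyl}-5-(trimethylsilyl)pent-4-en-1-ol, via B-alkyl-9-BBN adduct 10 (not isolated)
Conditions: 9-BBN, THF, 0 °C to rt; then NaOH, H2O2, 0 °C
Reagents that add atoms: 9-borabicyclo[3.3.1]nonane, B1C2CCCC1CCC2 (boron stays only in 10); hydrogen peroxide, OO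
Why: Hydroboration–oxidation with 9-BBN is anti-Markovnikov and touches only the monosubstituted alkene, not the hindered trisubstituted vinylsilane.

Step 6
Reactants: 11 (4E)-4-{[(tert-butyldiphenylsilyl)oxy]methyl}-5-(trimethylsilyl)pent-4-en-1-ol
Product: 12 (4E)-4-{[(tert-butyldiphenylsilyl)oxy]methyl}-5-(trimethylsilyl)pent-4-enal
Conditions: Dess–Martin periodinane, CH2Cl2, 0 °C to rt
Reagents that add atoms: none
Why: Dess–Martin oxidation takes the primary alcohol to the C1 aldehyde without affecting the vinylsilane or the silyl ether.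

Step 7
Reactants: 12 (4E)-4-{[(tert-butyldiphenylsilyl)oxy]methyl}-5-(trimethylsilyl)pent-4-enal; 4 (1-bromoethyl)triphenylphosphonium bromide
Product: 14 tert-butyl{[(2E,5Z)-6-bromo-2-[(trimethylsilyl)methylidene]hept-5-en-1-yl]oxy}diphenylsilane, via bromo ylide 13 (not isolated)
Conditions: 4, NaN(SiMe3)2, THF, −78 °C; then 12, DMPU, −78 °C to rt
Reagents that add atoms: none
Why: Wittig olefination with the α-bromo ylide (bromo analogue of the Stork–Zhao reaction) gives the 2-bromo-2-alkene with Br cis to the chain (expected about 8:1, E isomer removed by chromatography), which is the C1=C10 geometry of the target.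

Step 8
Reactants: 14 tert-butyl{[(2E,5Z)-6-bromo-2-[(trimethylsilyl)methylidene]hept-5-en-1-yl]oxy}diphenylsilane
Product: 15 tert-butyl{[(2E,5Z)-6-bromo-2-(iodomethylidene)hept-5-en-1-yl]oxy}diphenylsilane
Conditions: NIS, (CF3)2CHOH, 0 °C
Reagents that add atoms: N-iodosuccinimide, O=C1CCC(=O)N1I
Why: ipso-Iododesilylation of the vinylsilane (via the β-silyl cation, tertiary at C4) goes with retention, and the electron-poor alkenyl bromide is not attacked.

Step 9
Reactants: 16 but-2-yne-1,4-diol
Product: 17 4-[(tert-butyldiphenylsilyl)oxy]but-2-yn-1-ol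
Conditions: TBDPSCl (1 equiv), imidazole, 16 (3 equiv), DMF, 0 °C
Reagents that add atoms: tert-butyl(chloro)diphenylsilane, CC(C)(C)[Si](Cl)(c1ccccc1)c1ccccc1
Why: Statistical monosilylation (silyl ether formation) with excess cheap diol gives the mono-ether, and unreacted diol is washed out with water.

Step 10
Reactants: 17 4-[(tert-butyldiphenylsilyl)oxy]but-2-yn-1-ol; 6 allylmagnesium bromide
Product: 19 (2Z)-4-[(tert-butyldiphenylsilyl)oxy]-3-iodo-2-(prop-2-en-1-yl)but-2-en-1-ol, via alkenylmagnesium alkoxide 18 (not isolated)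
Conditions: allylMgBr (3 equiv), Et2O, reflux; then I2, THF, −40 to 0 °C
Reagents that add atoms: iodine, [I][I]
Why: Directed anti-allylmagnesiation then iodinolysis: allyl adds to C7 next to the free carbinol, Mg sits on C11 cis to the CH2O group, and iodine replaces Mg with retention, which fixes the tetrasubstituted C7=C11 geometry.

Step 11
Reactants: 19 (2Z)-4-[(tert-butyldiphenylsilyl)oxy]-3-iodo-2-(prop-2-en-1-yl)but-2-en-1-ol
Product: 20 (2E)-4-[(tert-butyldiphenylsilyl)oxy]-3-methyl-2-(prop-2-en-1-yl)but-2-en-1-ol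
Conditions: MeZnCl, Pd(PPh3)4 (5 mol%), THF, 50 °C
Reagents that add atoms: methylzinc chloride, C[Zn]Cl
Why: Negishi coupling of the alkenyl iodide under zerovalent palladium goes with retention and places the C13 methyl cis to C6.

Step 12
Reactants: 20 (2E)-4-[(tert-butyldiphenylsilyl)oxy]-3-methyl-2-(prop-2-en-1-yl)but-2-en-1-ol
Product: 21 {[(2E)-4-bromo-2-methyl-3-(prop-2-en-1-yl)but-2-en-1-yl]oxy}(tert-butyl)diphenylsilane
Conditions: CBr4, PPh3, CH2Cl2, 0 °C
Reagents that add atoms: tetrabromomethane, BrC(Br)(Br)Br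
Why: Appel bromination converts the primary allylic alcohol to the bromide by SN2 without allylic transposition.

Step 13
Reactants: 15 tert-butyl{[(2E,5Z)-6-bromo-2-(iodomethylidene)hept-5-en-1-yl]oxy}diphenylsilane; 21 {[(2E)-4-bromo-2-methyl-3-(prop-2-en-1-yl)but-2-en-1-yl]oxy}(tert-butyl)diphenylsilane
Product: 23 (2E,5E)-6-[(3Z)-4-bromopent-3-en-1-yl]-1,7-bis[(tert-butyldiphenylsilyl)oxy]-2-methyl-3-(prop-2-en-1-yl)hepta-2,5-diene, via alkenylmagnesium chloride 22 (not isolated)
Conditions: 15, i-PrMgCl·LiCl, THF, −20 to 0 °C; then Li2CuCl4 (5 mol%), 21, −40 to 0 °C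
Reagents that add atoms: isopropylmagnesium chloride–lithium chloride, CC(C)[Mg]Cl.[Li+].[Cl-] (Mg and Cl stay only in 22)
Why: Knochel iodine–magnesium exchange is selective for the alkenyl iodide over the alkenyl bromide and retains geometry, and the copper-catalysed Kochi/Linstrumelle-type coupling of the alkenyl Grignard with the allylic bromide occurs at the primary carbon (the other allyl terminus is fully substituted), forming C5–C6 with both alkene geometries intact.

Step 14
Reactants: 23 (2E,5E)-6-[(3Z)-4-bromopent-3-en-1-yl]-1,7-bis[(tert-butyldiphenylsilyl)oxy]-2-methyl-3-(prop-2-en-1-yl)hepta-2,5-diene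
Product: 24 (2E,5E)-6-[(3Z)-4-bromopent-3-en-1-yl]-2-methyl-3-(prop-2-en-1-yl)hepta-2,5-diene-1,7-diol
Conditions: HF·pyridine, pyridine, THF, 0 °C to rt
Reagents that add atoms: none
Why: Fluoride-mediated desilylation removes both TBDPS ethers at a stage where no acid- or base-sensitive group is present.

Step 15
Reactants: 24 (2E,5E)-6-[(3Z)-4-bromopent-3-en-1-yl]-2-methyl-3-(prop-2-en-1-yl)hepta-2,5-diene-1,7-diol
Product: 26 [(2R,3R)-2-[(3Z)-4-bromopent-3-en-1-yl]-3-{[(2R,3R)-3-(acetoxymethyl)-3-methyl-2-(prop-2-en-1-yl)oxiran-2-yl]methyl}oxiran-2-yl]methyl acetate, via bis-epoxy diol 25 (not isolated)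
Conditions: Ti(OiPr)4 (0.3 equiv), D-(−)-diethyl tartrate (0.36 equiv), t-BuOOH (2.2 equiv), 4 Å MS, CH2Cl2, −20 °C; then Et3N, Ac2O, DMAP (cat.), −20 to 0 °C
Reagents that add atoms: tert-butyl hydroperoxide, CC(C)(C)OO; acetic anhydride, CC(=O)OC(C)=O
Why: Double Sharpless asymmetric epoxidation: with D-(−)-tartrate both primary allylic alcohols are epoxidised from the same face of the mnemonic plane, setting C4 (R), C5 (R), C11 (R) and the C7 spiro centre (S in the target's CIP sense) under reagent control while the terminal alkene and the alkenyl bromide stay untouched, and in situ acetylation traps the sensitive epoxy alcohols.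

Step 16
Reactants: 26 [(2R,3R)-2-[(3Z)-4-bromopent-3-en-1-yl]-3-{[(2R,3R)-3-(acetoxymethyl)-3-methyl-2-(prop-2-en-1-yl)oxiran-2-yl]methyl}oxiran-2-yl]methyl acetate
Product: 28 [(2R,3R)-2-[(3Z)-4-bromopent-3-en-1-yl]-3-{[(2S,3R)-3-(acetoxymethyl)-3-methyl-2-(2-oxoethyl)oxiran-2-yl]methyl}oxiran-2-yl]methyl acetate, via vicinal diol 27 (not isolated)
Conditions: OsO4 (2 mol%), NaIO4, 2,6-lutidine, dioxane/H2O (3:1), rt
Reagents that add atoms: osmium tetroxide, O=[Os](=O)(=O)=O (oxygen carrier, re-formed by periodate); sodium periodate, [Na+].[O-]I(=O)(=O)=O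
Why: Lemieux–Johnson oxidation: OsO4 dihydroxylates only the monosubstituted alkene (the alkenyl bromide is electron-poor) and periodate cleaves the diol to the C9 aldehyde under near-neutral conditions tolerated by the epoxides, the acetates and the β,γ-epoxy aldehyde.

Step 17
Reactants: 28 [(2R,3R)-2-[(3Z)-4-bromopent-3-en-1-yl]-3-{[(2S,3R)-3-(acetoxymethyl)-3-methyl-2-(2-oxoethyl)oxiran-2-yl]methyl}oxiran-2-yl]methyl acetate
Product: 29 CNP0185847.2, (1(10)Z,4R,5R,7S,11R)-12,15-diacetoxy-4,5:7,11-diepoxygermacr-1(10)-en-9-one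
Conditions: Ir[dF(CF3)ppy]2(dtbbpy)PF6 (2 mol%), NiBr2(dme) (10 mol%), dtbbpy (10 mol%), quinuclidine (20 mol%), K2CO3, 1,4-dioxane (2 mM, syringe-pump addition), blue LEDs, rt
Reagents that add atoms: none
Why: Proposed new method: macrocyclising formyl C–H alkenylation by merged photoredox, hydrogen-atom-transfer and nickel catalysis; the photoexcited iridium complex oxidises quinuclidine to its radical cation, which abstracts the hydridic formyl hydrogen of 28 (polarity-matched; the other C–H bonds are epoxide, acetoxymethyl or allylic and not hydridic), zerovalent nickel adds oxidatively to the alkenyl C–Br bond with retention to give a divalent alkenylnickel bromide that captures the tethered acyl radical, and reductive elimination from trivalent nickel forms the C9–C10 bond and the Z-enone directly, while monovalent nickel is reduced back by the reduced photocatalyst and K2CO3 takes up HBr; high dilution favours ring closure, the primary acyl radical decarbonylates slowly at room temperature and the cis oxirane pre-folds the chain; the closest known reaction type is the intermolecular nickel/photoredox/HAT coupling of aldehydes with aryl, alkenyl and alkyl bromides to ketones, not yet shown for ring closure, for medium rings or for β,γ-epoxy aldehydes.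

## Compound list

1 | bromoethane | CCBr | starting material
2 | ethyltriphenylphosphonium bromide | CC[P+](c1ccccc1)(c1ccccc1)c1ccccc1.[Br-] | intermediate
3 | ethylidenetriphenylphosphorane | CC=P(c1ccccc1)(c1ccccc1)c1ccccc1 | intermediate
4 | (1-bromoethyl)triphenylphosphonium bromide (racemic) | CC(Br)[P+](c1ccccc1)(c1ccccc1)c1ccccc1.[Br-] | intermediate
5 | 3-(trimethylsilyl)prop-2-yn-1-ol | C[Si](C)(C)C#CCO | starting material
6 | allylmagnesium bromide | C=CC[Mg]Br | starting material
7 | bromomagnesium (2E)-3-(bromomagnesio)-2-(prop-2-en-1-yl)-3-(trimethylsilyl)prop-2-en-1-olate (Mg on C5 cis to CH2O) | C=CC/C(CO[Mg]Br)=C(/[Mg]Br)[Si](C)(C)C | intermediate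
8 | (2E)-2-[(trimethylsilyl)methylidene]pent-4-en-1-ol (SiMe3 cis to allyl) | C=CC/C(CO)=C\[Si](C)(C)C | intermediate
9 | tert-butyl(diphenyl){[(2E)-2-[(trimethylsilyl)methylidene]pent-4-en-1-yl]oxy}silane | C=CC/C(CO[Si](c1ccccc1)(c1ccccc1)C(C)(C)C)=C\[Si](C)(C)C | intermediate
10 | 9-[(4E)-4-{[(tert-butyldiphenylsilyl)oxy]methyl}-5-(trimethylsilyl)pent-4-en-1-yl]-9-borabicyclo[3.3.1]nonane | C[Si](C)(C)/C=C(\CCCB1C2CCCC1CCC2)CO[Si](c1ccccc1)(c1ccccc1)C(C)(C)C | intermediate
11 | (4E)-4-{[(tert-butyldiphenylsilyl)oxy]methyl}-5-(trimethylsilyl)pent-4-en-1-ol | C[Si](C)(C)/C=C(\CCCO)CO[Si](c1ccccc1)(c1ccccc1)C(C)(C)C | intermediate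
12 | (4E)-4-{[(tert-butyldiphenylsilyl)oxy]methyl}-5-(trimethylsilyl)pent-4-enal | C[Si](C)(C)/C=C(\CCC=O)CO[Si](c1ccccc1)(c1ccccc1)C(C)(C)C | intermediate
13 | (1-bromoethylidene)triphenylphosphorane | CC(Br)=P(c1ccccc1)(c1ccccc1)c1ccccc1 | intermediate
14 | tert-butyl{[(2E,5Z)-6-bromo-2-[(trimethylsilyl)methylidene]hept-5-en-1-yl]oxy}diphenylsilane | C/C(Br)=C/CC/C(CO[Si](c1ccccc1)(c1ccccc1)C(C)(C)C)=C\[Si](C)(C)C | intermediate
15 | tert-butyl{[(2E,5Z)-6-bromo-2-(iodomethylidene)hept-5-en-1-yl]oxy}diphenylsilane (fragment A; I cis to the C3 chain) | C/C(Br)=C/CC/C(CO[Si](c1ccccc1)(c1ccccc1)C(C)(C)C)=C\I | intermediate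
16 | but-2-yne-1,4-diol | OCC#CCO | starting material
17 | 4-[(tert-butyldiphenylsilyl)oxy]but-2-yn-1-ol | OCC#CCO[Si](c1ccccc1)(c1ccccc1)C(C)(C)C | intermediate
18 | bromomagnesium (2Z)-3-(bromomagnesio)-4-[(tert-butyldiphenylsilyl)oxy]-2-(prop-2-en-1-yl)but-2-en-1-olate (Mg on C11 cis to CH2O) | C=CC/C(CO[Mg]Br)=C(/[Mg]Br)CO[Si](c1ccccc1)(c1ccccc1)C(C)(C)C | intermediate
19 | (2Z)-4-[(tert-butyldiphenylsilyl)oxy]-3-iodo-2-(prop-2-en-1-yl)but-2-en-1-ol | C=CC/C(CO)=C(/I)CO[Si](c1ccccc1)(c1ccccc1)C(C)(C)C | intermediate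
20 | (2E)-4-[(tert-butyldiphenylsilyl)oxy]-3-methyl-2-(prop-2-en-1-yl)but-2-en-1-ol | C=CC/C(CO)=C(/C)CO[Si](c1ccccc1)(c1ccccc1)C(C)(C)C | intermediate
21 | {[(2E)-4-bromo-2-methyl-3-(prop-2-en-1-yl)but-2-en-1-yl]oxy}(tert-butyl)diphenylsilane (fragment B; CH2Br cis to methyl) | C=CC/C(CBr)=C(/C)CO[Si](c1ccccc1)(c1ccccc1)C(C)(C)C | intermediate
22 | [(1E,5Z)-6-bromo-2-{[(tert-butyldiphenylsilyl)oxy]methyl}hepta-1,5-dien-1-yl]magnesium chloride | C/C(Br)=C/CC/C(CO[Si](c1ccccc1)(c1ccccc1)C(C)(C)C)=C\[Mg]Cl | intermediate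
23 | (2E,5E)-6-[(3Z)-4-bromopent-3-en-1-yl]-1,7-bis[(tert-butyldiphenylsilyl)oxy]-2-methyl-3-(prop-2-en-1-yl)hepta-2,5-diene | C/C(Br)=C/CC/C(CO[Si](c1ccccc1)(c1ccccc1)C(C)(C)C)=C\C/C(CC=C)=C(\C)CO[Si](c1ccccc1)(c1ccccc1)C(C)(C)C | intermediate
24 | (2E,5E)-6-[(3Z)-4-bromopent-3-en-1-yl]-2-methyl-3-(prop-2-en-1-yl)hepta-2,5-diene-1,7-diol | C/C(Br)=C/CC/C(CO)=C\C/C(CC=C)=C(\C)CO | intermediate
25 | [(2R,3R)-2-[(3Z)-4-bromopent-3-en-1-yl]-3-{[(2R,3R)-3-(hydroxymethyl)-3-methyl-2-(prop-2-en-1-yl)oxiran-2-yl]methyl}oxiran-2-yl]methanol | C/C(Br)=C/CC[C@]1(CO)O[C@@H]1C[C@@]2(CC=C)O[C@]2(C)CO | intermediate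
26 | [(2R,3R)-2-[(3Z)-4-bromopent-3-en-1-yl]-3-{[(2R,3R)-3-(acetoxymethyl)-3-methyl-2-(prop-2-en-1-yl)oxiran-2-yl]methyl}oxiran-2-yl]methyl acetate | C/C(Br)=C/CC[C@]1(COC(C)=O)O[C@@H]1C[C@@]2(CC=C)O[C@]2(C)COC(C)=O | intermediate
27 | vicinal diol from 26 (CH2CH(OH)CH2OH in place of allyl; carbinol epimers) | C/C(Br)=C/CC[C@]1(COC(C)=O)O[C@@H]1C[C@@]2(CC(O)CO)O[C@]2(C)COC(C)=O | intermediate
28 | [(2R,3R)-2-[(3Z)-4-bromopent-3-en-1-yl]-3-{[(2S,3R)-3-(acetoxymethyl)-3-methyl-2-(2-oxoethyl)oxiran-2-yl]methyl}oxiran-2-yl]methyl acetate (seco bromo-aldehyde) | C/C(Br)=C/CC[C@]1(COC(C)=O)O[C@@H]1C[C@@]2(CC=O)O[C@]2(C)COC(C)=O | intermediate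
29 | CNP0185847.2, (1(10)Z,4R,5R,7S,11R)-12,15-diacetoxy-4,5:7,11-diepoxygermacr-1(10)-en-9-one (cyclodec-1(10)-en-9-one with cis-fused C4–C5 oxirane, C7 spiro-oxirane, CH2OAc on C4 and on C11) | CC(=O)OC[C@]12CC/C=C(/C)C(=O)C[C@]3(C[C@H]1O2)O[C@]3(C)COC(C)=O | target

## Step count and risks

Total step count: 17. Longest linear sequence: 11 steps (steps 3 to 8, then 13 to 17).

Step 17 (the proposed new step). Risks are hydrogen abstraction at other sites, base-induced opening of the β,γ-epoxy aldehyde or ketone, and oligomerisation instead of ring closure. The fallback uses known chemistry and sets out from 28. A Nozaki–Hiyama–Kishi ring closure (CrCl2 in excess, NiCl2 catalytic, DMSO/THF, high dilution, rt) joins C9 and C10 and gives the macrocyclic allylic alcohol F1 as a mixture of C9 epimers. Dess–Martin periodinane buffered with NaHCO3 then oxidises both epimers to the enone, and the fallback comes back to the route at 29.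

Step 10. The alkenylmagnesium 18 carries a silyloxy group β to magnesium and may eliminate to an allene, and addition to the internal alkyne may be slow. The fallback sets out from 5 and avoids any β-leaving group. CuI-catalysed anti-methylmagnesiation of 5 with MeMgCl (Duboudin conditions), followed by trapping of the α-silyl alkenylmagnesium with allyl bromide, gives (2E)-2-methyl-3-(trimethylsilyl)hexa-2,5-dien-1-ol F2. TBDPSCl and imidazole give the silyl ether F3. NIS in (CF3)2CHOH replaces silicon by iodine with retention to give the alkenyl iodide F4. Lithium–iodine exchange with t-BuLi at −78 °C and addition to paraformaldehyde installs the C6 carbinol, and the fallback comes back to the route at 20.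

Step 13. The exchange may not fully discriminate iodide from bromide, and the copper step may give some SN2′ product or homocoupling. The fallback reverses the polarity of the two partners and sets out from 21. Miyaura borylation of 21 with bis(pinacolato)diboron and Pd2(dba)3 gives the allyl pinacolboronate F5. A ligand-controlled, α-selective Suzuki–Miyaura coupling of F5 with 15 (Pd(OAc)2, bulky biarylphosphine, K3PO4, THF/H2O, rt) follows, in which zerovalent palladium inserts into the C–I bond and leaves the C–Br bond alone. The fallback comes back to the route at 23.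

## Further compounds

F1 | step 17 | macrocyclic allylic alcohol (9-hydroxy analogue of 29, C9 epimers) | CC(=O)OC[C@]12CC/C=C(/C)C(O)C[C@]3(C[C@H]1O2)O[C@]3(C)COC(C)=O
F2 | step 10 | (2E)-2-methyl-3-(trimethylsilyl)hexa-2,5-dien-1-ol | OC/C(C)=C(\CC=C)[Si](C)(C)C
F3 | step 10 | silyl ether, tert-butyl{[(2E)-2-methyl-3-(trimethylsilyl)hexa-2,5-dien-1-yl]oxy}diphenylsilane | CC(C)(C)[Si](OC/C(C)=C(\CC=C)[Si](C)(C)C)(c1ccccc1)c1ccccc1
F4 | step 10 | alkenyl iodide, tert-butyl{[(2E)-3-iodo-2-methylhexa-2,5-dien-1-yl]oxy}diphenylsilane | CC(C)(C)[Si](OC/C(C)=C(\CC=C)I)(c1ccccc1)c1ccccc1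
F5 | step 13 | allyl pinacolboronate, tert-butyl{[(2Z)-2-methyl-3-(prop-2-en-1-yl)-4-(4,4,5,5-tetramethyl-1,3,2-dioxaborolan-2-yl)but-2-en-1-yl]oxy}diphenylsilane | C=CC/C(CB1OC(C)(C)C(C)(C)O1)=C(/C)CO[Si](c1ccccc1)(c1ccccc1)C(C)(C)C
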